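Read at 12 min, the amber flask should show a flat line, and what matters is how close that line sits to its ceiling. Amber has the charge of the grey run, so the grey readings serve as its early history.

| flask | E | X | L | time |
|---|---|---|---|---|
| grey | 1.00 M | 0.800 M | 0.0500 M |  |
| ochre | 0.600 M | 0.400 M | 0.0500 M |  |
| teal | 1.00 M | 0.800 M | 0.0250 M |  |
| red | 3.00 M | 0.800 M | 0.0500 M |  |
| amber | 1.00 M | 0.800 M | 0.0500 M | 12 min |

| run | time / min | [Z] / M |
|---|---|---|
| grey run | 1.0 | 0.302 |
| grey run | 2.1 | 0.565 |
| grey run | 3.1 | 0.680 |
| grey run | 4.1 | 0.735 |
| grey run | 5.2 | 0.766 |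
| grey run | 6.2 | 0.779 |
| ochre run | 1.0 | 0.089 |
| ochre run | 2.1 | 0.183 |
| ochre run | 3.1 | 0.245 |
| ochre run | 4.1 | 0.294 |
| ochre run | 5.2 | 0.330 |
| ochre run | 6.2 | 0.344 |
| teal run | 1.0 | 0.187 |
| teal run | 2.1 | 0.460 |
| teal run | 3.1 | 0.616 |
| teal run | 4.1 | 0.697 |
| teal run | 5.2 | 0.743 |
| teal run | 6.2 | 0.767 |
| red run | 1.0 | 0.599 |
| red run | 2.1 | 0.790 |
| red run | 3.1 | 0.794 |
| red run | 4.1 | 0.801 |
| red run | 5.2 | 0.798 |
| red run | 6.2 | 0.800 |

(readings scatter by 0.003 M)

- Overall: E + X -> Z, with L as catalyst.
- Constant volume, constant temperature.
- The analysis sees a species whether free or bound.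
- "The second partner" is X.
- An order is taken over about fifteen percent of the charge, up and down.

* how the opening rate goes with [L] round the charge of the grey run: the exponent of the rate at two percent of E gone to Z
* how the opening rate goes with [E] round the charge of the grey run: the exponent of the rate at two percent of E gone to Z (one fixed amount of Z, the same in the runs compared)
* the ochre run starts with 0.400 M less of E and of X than the grey run, and with no Z. Compared where both hold the same amount of E, once fifteen percent of what the ochre run was charged with has turned into Z, is the ochre run faster, slower or alike (within a tenth)?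
* Z in the amber run at 12 min, as a share of the E charged

I keep a ledger of X, the limiting reagent, since amber holds 0.800 M of X on 1.00 M of E. Each Z takes one X, and the red run supports booking no other entry: its last reading is 0.800 M on 0.800 M of X charged. So in amber the books close with 0.200 M of E over, free and bound forms counted together, and I call the ceiling share the charge of X divided by the charge of E:

ceiling share = c(X) charged / c(E) charged = 80.0%

That is the end state. The approach comes from the open entry, the X not yet booked as Z, in the grey run:

first entry, open at 4.1 min: 0.800 M − 0.735 M = 0.0650 M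

second entry, open at 6.2 min: 0.800 M − 0.779 M = 0.0210 M

closing constant, read from these two: 0.538 min⁻¹

I treat this stretch of the grey run as pseudo-first-order in X, an assumption of mine; over it the E left in the grey run moves from 0.265 M to 0.221 M. Carrying the open entry on to the time of reading in amber gives:

open at 12 min: 0.0210 M × exp(−0.538 min⁻¹ × 5.80 min) = 9.27 × 10⁻⁴ M

My estimate for amber is then 79.9% of the E charged. The reckoned open entry is smaller than the scatter of 0.003 M, so I expect a repeat reading at that time to lie within the scatter of the ceiling.

The forecast gives 79.9% for amber, with a range of 79.3% to 80.2%, and its ground there is that “X is limiting”. It puts the order in L at 0.85 (0.7 to 1) and the order in E at 0.75 (0.5 to 1), and it calls the ochre run slower.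

The amber flask gives 79.9%, with orders of 0.88 in L and 0.53 in E, and ochre is slower: where ochre and grey hold the same amount of E, the rate of ochre over that of grey is 0.41. The forecast parts from the flask on the order in E, at 0.75 against 0.53.

    L + E ⇌ LE, settled at all times (0.7690 M⁻¹)
    LE + X → Z + L + G (18.66 M⁻¹ min⁻¹)
    E + X + Z → 2 Z (3.012 M⁻² min⁻¹)
    2 E ⇌ E2, settled at all times (0.6180 M⁻¹)

The red run holds the same X on 3.00 M of E, so its ceiling share is 26.7%, and a quarter of its E is 0.750 M, or 93.8% of its X. At two percent of the grey E turned, red runs at 0.40 M min⁻¹ against 0.25 M min⁻¹ for grey, yet red comes to a quarter of its own E charged later than grey comes to a quarter of its own, at 1.55 min against 0.837 min.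

Readings and results were generated by integration for substances that don't exist, noise included.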